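**Plan**

- Cuts: with the protecting groups set aside, the two ester bonds that join a carboxyl oxygen to a stereocentre (acrylate O–CH and benzofuran C3-carboxylate O–CH) are cut together. This leaves a benzofuran diacid and two molecules of one (S)-aryl-lactate. The diacid is then cut at the acrylic C=C bond, at the O1–C2 and C3–CO2 bonds of furan ring B, and at the bond between benzene ring A and an alkyne.
- Forward: ring A (5-iodovanillin) and catechol ring C are joined through an alkyne; furan ring B, the only ring made, closes with uptake of CO; the acrylic acid is added; both arms (catechol rings D and E) are attached in one step; aqueous acid removes every protecting group.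
- Feature used: each stereocentre is a secondary sp3 carbon bonded to the ester oxygen, to a carboxyl carbon and to the CH2 group of a catechol ring (D or E). A carbon next to a carbonyl group is displaced cleanly by SN2, and its (R) configuration is the mirror image of the (S) centre of L-DOPA.
- Stereochemistry: both centres come from L-DOPA. Diazotisation exchanges NH2 for OH with retention, and the esterification then inverts (S) to (R). The E-alkene is set by the Knoevenagel–Doebner condensation.
- Protecting groups: methyl ethers carry the core through the metal-catalysed steps and are exchanged for methoxymethyl ethers before any ester link exists, so that the end game needs only aqueous acid.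

Key step: step 11

Assumption: Fmoc-L-DOPA(acetonide)-OH, the catechol-protected L-DOPA sold for peptide synthesis, is taken as the commercial chiral starting material, because HNO2 would oxidise the free catechol of L-DOPA itself.

**Route**

Step 1
Reactants: 1 5-iodovanillin (4-hydroxy-3-iodo-5-methoxybenzaldehyde)
Product: 2 4-formyl-2-iodo-6-methoxyphenyl acetate
Conditions: Ac2O, pyridine, DMAP (cat.), CH2Cl2, 0 °C to rt
Reagents that add atoms: acetic anhydride, CC(=O)OC(C)=O
Why: DMAP-catalysed O-acetylation (nucleophilic acyl substitution) of the acidic phenol should be fast and masks the hydroxyl, so that the alkynylphenol formed later cannot cyclise before carbon monoxide is present.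

Step 2
Reactants: 2 4-formyl-2-iodo-6-methoxyphenyl acetate; 3 4-ethynyl-1,2-dimethoxybenzene
Product: 4 2-[(3,4-dimethoxyphenyl)ethynyl]-4-formyl-6-methoxyphenyl acetate
Conditions: PdCl2(PPh3)2 (3 mol %), CuI (5 mol %), Et3N, THF, rt, degassed
Reagents that add atoms: none
Why: Sonogashira coupling, in which the aryl iodide activated by the para formyl group should undergo oxidative addition to zerovalent palladium at room temperature while the aryl acetate, the aldehyde and the methyl ethers stay inert to CuI and Et3N.

Step 3
Reactants: 4 2-[(3,4-dimethoxyphenyl)ethynyl]-4-formyl-6-methoxyphenyl acetate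
Product: 6 methyl 2-(3,4-dimethoxyphenyl)-5-formyl-7-methoxy-1-benzofuran-3-carboxylate, via free alkynylphenol 5 (not isolated)
Conditions: PdCl2 (10 mol %), CuCl2 (3 equiv), NaOAc, K2CO3, CO (1 atm), MeOH, rt
Reagents that add atoms: carbon monoxide, [C-]#[O+]; methanol, CO
Why: Oxidative alkoxycarbonylative cyclisation of an o-alkynylphenol, in which K2CO3 in MeOH cleaves the aryl acetate to phenol 5, its oxygen adds 5-endo-dig to the alkyne activated by divalent palladium, the 3-benzofuranylpalladium species inserts CO and is methanolysed to the ester, and CuCl2 returns zerovalent palladium to the divalent state.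

Step 4
Reactants: 6 methyl 2-(3,4-dimethoxyphenyl)-5-formyl-7-methoxy-1-benzofuran-3-carboxylate
Product: 7 (E)-3-[2-(3,4-dimethoxyphenyl)-7-methoxy-3-(methoxycarbonyl)-1-benzofuran-5-yl]prop-2-enoic acid
Conditions: CH2(CO2H)2 (3 equiv), pyridine, piperidine (cat.), 90 °C
Reagents that add atoms: malonic acid, OC(=O)CC(=O)O
Why: Knoevenagel–Doebner condensation, in which piperidine activates the aldehyde as an iminium ion toward malonic acid and decarboxylative elimination in hot pyridine should give the thermodynamically preferred E-acrylic acid, the hindered methyl ester being inert to these anhydrous amine conditions.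

Step 5
Reactants: 7 (E)-3-[2-(3,4-dimethoxyphenyl)-7-methoxy-3-(methoxycarbonyl)-1-benzofuran-5-yl]prop-2-enoic acid
Product: 8 (E)-3-[2-(3,4-dihydroxyphenyl)-7-hydroxy-3-(methoxycarbonyl)-1-benzofuran-5-yl]prop-2-enoic acid
Conditions: BBr3 (8 equiv), CH2Cl2, −78 °C to 0 °C; then H2O
Reagents that add atoms: none
Why: Lewis-acid ether cleavage (BBr3 demethylation), in which boron coordinates each aryl ether oxygen and bromide removes the methyl group by SN2 much faster than the conjugated methyl ester is attacked, placed here so that no strong Lewis acid is needed once the sensitive ester links exist.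

Step 6
Reactants: 8 (E)-3-[2-(3,4-dihydroxyphenyl)-7-hydroxy-3-(methoxycarbonyl)-1-benzofuran-5-yl]prop-2-enoic acid
Product: 9 methoxymethyl (E)-3-{2-[3,4-bis(methoxymethoxy)phenyl]-3-(methoxycarbonyl)-7-(methoxymethoxy)-1-benzofuran-5-yl}prop-2-enoate
Conditions: MOMCl (6 equiv), iPr2NEt (8 equiv), CH2Cl2–DMF, 0 °C to rt
Reagents that add atoms: chloromethyl methyl ether, COCCl
Why: O-alkylation with an alpha-chloro ether, in which the phenoxides and the carboxylate capture the methoxymethyl oxocarbenium ion, so that three base-stable but acid-labile acetals are installed in one operation and the transient methoxymethyl ester is removed in the next step.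

Step 7
Reactants: 9 methoxymethyl (E)-3-{2-[3,4-bis(methoxymethoxy)phenyl]-3-(methoxycarbonyl)-7-(methoxymethoxy)-1-benzofuran-5-yl}prop-2-enoate
Product: 10 (E)-3-{2-[3,4-bis(methoxymethoxy)phenyl]-3-carboxy-7-(methoxymethoxy)-1-benzofuran-5-yl}prop-2-enoic acid (core diacid)
Conditions: LiOH·H2O (8 equiv), THF–MeOH–H2O, 50 °C; then 1 M HCl to pH 3 at 0 °C
Reagents that add atoms: lithium hydroxide, [Li+].[OH-]
Why: Saponification (acyl–oxygen ester hydrolysis), in which hydroxide cleaves the reactive methoxymethyl ester at once and the hindered benzofuran-3-carboxylate on warming, whereas the aryl methoxymethyl acetals are inert to base and the acrylate, present as its carboxylate, resists conjugate addition.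

Step 8
Reactants: 11 Fmoc-L-DOPA(acetonide)-OH, (S)-3-(2,2-dimethyl-1,3-benzodioxol-5-yl)-2-{[(9H-fluoren-9-ylmethoxy)carbonyl]amino}propanoic acid
Product: 12 (S)-2-amino-3-(2,2-dimethyl-1,3-benzodioxol-5-yl)propanoic acid
Conditions: piperidine–DMF (1:4), rt; then trituration with Et2O
Reagents that add atoms: none
Why: Fmoc cleavage by E1cB elimination, in which piperidine removes the acidic fluorenyl proton, the carbamate collapses with loss of CO2 and the dibenzofulvene is trapped by piperidine, while the ketal and the stereocentre of the amino acid are untouched.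

Step 9
Reactants: 12 (S)-2-amino-3-(2,2-dimethyl-1,3-benzodioxol-5-yl)propanoic acid
Product: 14 (S)-3-(2,2-dimethyl-1,3-benzodioxol-5-yl)-2-hydroxypropanoic acid, via alpha-lactone 13 (not isolated)
Conditions: NaNO2 (1.5 equiv), 0.5 M H2SO4, H2O–1,4-dioxane, 0 °C to rt
Reagents that add atoms: water, O
Why: Diazotisation of an alpha-amino acid with hydrolysis, in which the neighbouring carboxylate displaces N2 from the diazonium ion with inversion to give alpha-lactone 13 and water opens it with a second inversion, so the (S) configuration should be retained, the ketal shielding the catechol from oxidation by HNO2 and surviving cold dilute acid.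

Step 10
Reactants: 14 (S)-3-(2,2-dimethyl-1,3-benzodioxol-5-yl)-2-hydroxypropanoic acid
Product: 15 tert-butyl (S)-3-(2,2-dimethyl-1,3-benzodioxol-5-yl)-2-hydroxypropanoate
Conditions: Cl3CC(=NH)OtBu (2.5 equiv), CH2Cl2–cyclohexane, rt
Reagents that add atoms: tert-butyl 2,2,2-trichloroacetimidate, CC(C)(C)OC(=N)C(Cl)(Cl)Cl
Why: Imidate esterification without added acid, in which only the carboxylic acid is acidic enough to protonate the trichloroacetimidate and capture the tert-butyl cation, so the secondary alcohol should stay free and no bond at the stereocentre is touched.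

Step 11
Reactants: 10 (E)-3-{2-[3,4-bis(methoxymethoxy)phenyl]-3-carboxy-7-(methoxymethoxy)-1-benzofuran-5-yl}prop-2-enoic acid; 15 tert-butyl (S)-3-(2,2-dimethyl-1,3-benzodioxol-5-yl)-2-hydroxypropanoate (2.6 equiv)
Product: 17 fully protected schizotenuin A (three methoxymethyl ethers; two acetonides; two tert-butyl esters; both stereocentres R), via acrylate monoester 16 (not isolated)
Conditions: PPh3 (3 equiv), DIAD (3 equiv, added dropwise), THF, 0 °C to rt
Reagents that add atoms: none
Why: PPh3 adds to DIAD to give a betaine that is protonated by a carboxylic acid of 10 and then transfers phosphorus to the hydroxyl of 15, and the carboxylate displaces triphenylphosphine oxide from the alkoxyphosphonium ion by backside SN2 attack, expected first at the unhindered acrylic acid (monoester 16) and then at the benzofuran-3-carboxylic acid. The closest known reaction type is the Mitsunobu esterification of alpha-hydroxy esters such as lactates and 3-aryl-lactates with carboxylic acids, which is known to proceed with inversion. No ring is closed, the two new bonds being acyclic oxygen–carbon bonds. Each new stereocentre is controlled by the substrate: the (S) centre of 15, taken from L-DOPA, becomes (R) because the carboxylate oxygen enters anti to the departing phosphine oxide. The step needs substitution to win over beta-elimination toward a cinnamate, ionisation and acyl transfer with retention, and the ester carbonyl next to the reacting carbon secures this by accelerating SN2 and destabilising a cation, helped by the weak basicity of the carboxylates and by the masking of all three phenols so that only carboxylates can be alkylated. Because the acid reacts through its oxygen and not through its carbonyl carbon, the hindered 2-arylbenzofuran-3-carboxylic acid, a poor partner in acyl-activation chemistry, should still be esterified.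

Step 12
Reactants: 17 fully protected schizotenuin A
Product: 18 schizotenuin A
Conditions: TFA–H2O (9:1), 0 °C to rt, argon; evaporation, reversed-phase chromatography
Reagents that add atoms: none
Why: Global acidolysis (SN1-type cleavage of acetals, ketals and tert-butyl esters), in which the three aryl methoxymethyl ethers, the two catechol isopropylidene ketals and the two tert-butyl esters all ionise in aqueous TFA, water in excess traps the released cations, and the two secondary ester links, the E-acrylate and the stereocentres alpha to the carboxyl groups are stable to acid at room temperature, so the (R,R) configuration is carried unchanged into the target.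

**Compound list**

1 | 5-iodovanillin (4-hydroxy-3-iodo-5-methoxybenzaldehyde) | O=Cc1cc(OC)c(O)c(I)c1 | starting material
2 | 4-formyl-2-iodo-6-methoxyphenyl acetate | O=Cc1cc(OC)c(OC(C)=O)c(I)c1 | intermediate
3 | 4-ethynyl-1,2-dimethoxybenzene | C#Cc1ccc(OC)c(OC)c1 | starting material
4 | 2-[(3,4-dimethoxyphenyl)ethynyl]-4-formyl-6-methoxyphenyl acetate | O=Cc1cc(OC)c(OC(C)=O)c(C#Cc2ccc(OC)c(OC)c2)c1 | intermediate
5 | 3-[(3,4-dimethoxyphenyl)ethynyl]-4-hydroxy-5-methoxybenzaldehyde (not isolated) | O=Cc1cc(OC)c(O)c(C#Cc2ccc(OC)c(OC)c2)c1 | intermediate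
6 | methyl 2-(3,4-dimethoxyphenyl)-5-formyl-7-methoxy-1-benzofuran-3-carboxylate | O=Cc1cc(OC)c2oc(-c3ccc(OC)c(OC)c3)c(C(=O)OC)c2c1 | intermediate
7 | (E)-3-[2-(3,4-dimethoxyphenyl)-7-methoxy-3-(methoxycarbonyl)-1-benzofuran-5-yl]prop-2-enoic acid | O=C(O)/C=C/c1cc(OC)c2oc(-c3ccc(OC)c(OC)c3)c(C(=O)OC)c2c1 | intermediate
8 | (E)-3-[2-(3,4-dihydroxyphenyl)-7-hydroxy-3-(methoxycarbonyl)-1-benzofuran-5-yl]prop-2-enoic acid | O=C(O)/C=C/c1cc(O)c2oc(-c3ccc(O)c(O)c3)c(C(=O)OC)c2c1 | intermediate
9 | methoxymethyl (E)-3-{2-[3,4-bis(methoxymethoxy)phenyl]-3-(methoxycarbonyl)-7-(methoxymethoxy)-1-benzofuran-5-yl}prop-2-enoate | O=C(OCOC)/C=C/c1cc(OCOC)c2oc(-c3ccc(OCOC)c(OCOC)c3)c(C(=O)OC)c2c1 | intermediate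
10 | (E)-3-{2-[3,4-bis(methoxymethoxy)phenyl]-3-carboxy-7-(methoxymethoxy)-1-benzofuran-5-yl}prop-2-enoic acid (core diacid) | O=C(O)/C=C/c1cc(OCOC)c2oc(-c3ccc(OCOC)c(OCOC)c3)c(C(=O)O)c2c1 | intermediate
11 | Fmoc-L-DOPA(acetonide)-OH, (S)-3-(2,2-dimethyl-1,3-benzodioxol-5-yl)-2-{[(9H-fluoren-9-ylmethoxy)carbonyl]amino}propanoic acid | O=C(N[C@@H](Cc1ccc2OC(C)(C)Oc2c1)C(=O)O)OCC1c2ccccc2-c2ccccc21 | starting material
12 | (S)-2-amino-3-(2,2-dimethyl-1,3-benzodioxol-5-yl)propanoic acid | N[C@@H](Cc1ccc2OC(C)(C)Oc2c1)C(=O)O | intermediate
13 | (R)-3-[(2,2-dimethyl-1,3-benzodioxol-5-yl)methyl]oxiran-2-one (alpha-lactone, not isolated) | O1[C@H](Cc2ccc3OC(C)(C)Oc3c2)C1=O | intermediate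
14 | (S)-3-(2,2-dimethyl-1,3-benzodioxol-5-yl)-2-hydroxypropanoic acid | O[C@@H](Cc1ccc2OC(C)(C)Oc2c1)C(=O)O | intermediate
15 | tert-butyl (S)-3-(2,2-dimethyl-1,3-benzodioxol-5-yl)-2-hydroxypropanoate | O[C@@H](Cc1ccc2OC(C)(C)Oc2c1)C(=O)OC(C)(C)C | intermediate
16 | 2-[3,4-bis(methoxymethoxy)phenyl]-5-[(E)-3-{[(2R)-1-tert-butoxy-3-(2,2-dimethyl-1,3-benzodioxol-5-yl)-1-oxopropan-2-yl]oxy}-3-oxoprop-1-en-1-yl]-7-(methoxymethoxy)-1-benzofuran-3-carboxylic acid (acrylate monoester, not isolated) | O=C(/C=C/c1cc(OCOC)c2oc(-c3ccc(OCOC)c(OCOC)c3)c(C(=O)O)c2c1)O[C@H](Cc1ccc2OC(C)(C)Oc2c1)C(=O)OC(C)(C)C | intermediate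
17 | (2R)-1-tert-butoxy-3-(2,2-dimethyl-1,3-benzodioxol-5-yl)-1-oxopropan-2-yl 2-[3,4-bis(methoxymethoxy)phenyl]-5-[(E)-3-{[(2R)-1-tert-butoxy-3-(2,2-dimethyl-1,3-benzodioxol-5-yl)-1-oxopropan-2-yl]oxy}-3-oxoprop-1-en-1-yl]-7-(methoxymethoxy)-1-benzofuran-3-carboxylate (fully protected schizotenuin A) | O=C(/C=C/c1cc(OCOC)c2oc(-c3ccc(OCOC)c(OCOC)c3)c(C(=O)O[C@H](Cc3ccc4OC(C)(C)Oc4c3)C(=O)OC(C)(C)C)c2c1)O[C@H](Cc1ccc2OC(C)(C)Oc2c1)C(=O)OC(C)(C)C | intermediate
18 | schizotenuin A, (R,R) | O=C(/C=C/c1cc(O)c2oc(-c3ccc(O)c(O)c3)c(C(=O)O[C@H](Cc3ccc(O)c(O)c3)C(=O)O)c2c1)O[C@H](Cc1ccc(O)c(O)c1)C(=O)O | target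

**Step count and risks**

Total step count: 12. Longest linear sequence: 9 steps (steps 1 to 7, then 11 and 12, from 5-iodovanillin); the lactate arm takes steps 8 to 10.

Steps most likely to fail:

Step 11. The second esterification at the hindered benzofuran-3-carboxylic acid may stay incomplete, the activated lactate may undergo beta-elimination, or acyl transfer through an anhydride may cause partial retention. The fallback keeps the same two oxygen–carbon bonds and the inversion but places the leaving group on the lactate beforehand; it sets out from 15 and 10 and returns to the route at 17. Treatment of 15 with Tf2O and 2,6-lutidine in CH2Cl2 at −78 °C should give, with retention, tert-butyl (S)-3-(2,2-dimethyl-1,3-benzodioxol-5-yl)-2-{[(trifluoromethyl)sulfonyl]oxy}propanoate F1. Added cold to the dicaesium salt of 10 (Cs2CO3, DMF, −20 °C to rt), it should be displaced by each carboxylate by SN2, again with inversion, to give 17.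

Step 12. The formaldehyde and methoxymethyl cations released from three acetals may be captured by the electron-rich catechol rings, or acetal cleavage may stay incomplete under conditions mild enough for the ester links. The fallback replaces the methoxymethyl ethers by allyl ethers, which are removed without any electrophilic fragment; it sets out from 8 and returns to the route at 18. Allyl bromide and K2CO3 in DMF should convert 8 into prop-2-enyl (E)-3-{2-[3,4-bis(prop-2-enyloxy)phenyl]-3-(methoxycarbonyl)-7-(prop-2-enyloxy)-1-benzofuran-5-yl}prop-2-enoate F2. LiOH in THF–MeOH–H2O should then give (E)-3-{2-[3,4-bis(prop-2-enyloxy)phenyl]-3-carboxy-7-(prop-2-enyloxy)-1-benzofuran-5-yl}prop-2-enoic acid F3. Coupling with 15 under the conditions of step 11 should give the tris(allyl ether) bis[(R)-lactate] ester F4. Allyl transfer to morpholine with Pd(PPh3)4 in THF should free the phenols to give the triphenol bis[(R)-lactate] ester that still carries both acetonides and both tert-butyl esters F5. TFA–H2O then releases only acetone and 2-methylpropene and should give 18.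

Step 3. The 3-benzofuranylpalladium intermediate may be protonated before CO insertion, or the phenoxide may cyclise under base or copper without carbonylation, so that the ring closes without the C3 carboxyl carbon. The fallback separates ring closure from carbonylation; it sets out from 4 and returns to the route at 6. Brief treatment of 4 with K2CO3 in MeOH at 0 °C should allow phenol 5 to be isolated. Iodocyclisation with I2 and NaHCO3 in MeCN should give 2-(3,4-dimethoxyphenyl)-3-iodo-7-methoxy-1-benzofuran-5-carbaldehyde F6. Alkoxycarbonylation of this aryl iodide (Pd(OAc)2, 1,1'-bis(diphenylphosphino)ferrocene, CO, Et3N, MeOH–DMF, 70 °C) should give 6.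

**Further compounds**

F1 | step 11 | tert-butyl (S)-3-(2,2-dimethyl-1,3-benzodioxol-5-yl)-2-{[(trifluoromethyl)sulfonyl]oxy}propanoate | O=S(=O)(O[C@@H](Cc1ccc2OC(C)(C)Oc2c1)C(=O)OC(C)(C)C)C(F)(F)F
F2 | step 12 | prop-2-enyl (E)-3-{2-[3,4-bis(prop-2-enyloxy)phenyl]-3-(methoxycarbonyl)-7-(prop-2-enyloxy)-1-benzofuran-5-yl}prop-2-enoate | O=C(OCC=C)/C=C/c1cc(OCC=C)c2oc(-c3ccc(OCC=C)c(OCC=C)c3)c(C(=O)OC)c2c1
F3 | step 12 | (E)-3-{2-[3,4-bis(prop-2-enyloxy)phenyl]-3-carboxy-7-(prop-2-enyloxy)-1-benzofuran-5-yl}prop-2-enoic acid | O=C(O)/C=C/c1cc(OCC=C)c2oc(-c3ccc(OCC=C)c(OCC=C)c3)c(C(=O)O)c2c1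
F4 | step 12 | tris(allyl ether) bis[(R)-lactate] ester (both acetonides and both tert-butyl esters in place) | O=C(/C=C/c1cc(OCC=C)c2oc(-c3ccc(OCC=C)c(OCC=C)c3)c(C(=O)O[C@H](Cc3ccc4OC(C)(C)Oc4c3)C(=O)OC(C)(C)C)c2c1)O[C@H](Cc1ccc2OC(C)(C)Oc2c1)C(=O)OC(C)(C)C
F5 | step 12 | triphenol bis[(R)-lactate] ester (both acetonides and both tert-butyl esters in place) | O=C(/C=C/c1cc(O)c2oc(-c3ccc(O)c(O)c3)c(C(=O)O[C@H](Cc3ccc4OC(C)(C)Oc4c3)C(=O)OC(C)(C)C)c2c1)O[C@H](Cc1ccc2OC(C)(C)Oc2c1)C(=O)OC(C)(C)C
F6 | step 3 | 2-(3,4-dimethoxyphenyl)-3-iodo-7-methoxy-1-benzofuran-5-carbaldehyde | O=Cc1cc(OC)c2oc(-c3ccc(OC)c(OC)c3)c(I)c2c1
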